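Rings are lettered A to E from the 2,4,6-trihydroxyphenoxy end; B1 carries the oxygen to ring A and B5 the oxygen to ring C. Ring B is not joined by ether coupling but grown on an ethynyl ether of the CDE unit: the alkyne supplies B5 (with its ether oxygen) and B6, and 2,3-dimethoxycyclobutenone supplies B1–B4 with the B3 and B4 oxygens. One thermal benzannulation forms B1–B6, B4–B5 and B1–B2 and frees the B1 hydroxyl meta to the B5 oxygen. The precursor is the permethylated CDE aryloxyacetylene, assembled by two copper-catalysed etherifications and two Baeyer–Villiger unmaskings. Ullmann attachment of ring A and global demethylation finish the route.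

Key step: step 10

Remark on the chemistry: the target is achiral; 17, 18 and 21 each carry one stereocentre, are formed as racemates and lose it later, and the terminal aryloxyacetylene 15 is assumed to be handled only as a cold solution and used at once.

Step 1
Reactants: 1 syringaldehyde (4-hydroxy-3,5-dimethoxybenzaldehyde); 2 3,4,5-trimethoxyphenylboronic acid
Product: 3 DE aldehyde 3,5-dimethoxy-4-(3,4,5-trimethoxyphenoxy)benzaldehyde
Conditions: Cu(OAc)2 (20 mol %), pyridine, 4 Å MS, O2 (1 atm), CH2Cl2, rt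
Reagents that add atoms: none
Why: Chan–Lam coupling of a phenol with an arylboronic acid proceeds at room temperature even with 2,6-disubstituted phenols and leaves the aldehyde untouched.

Step 2
Reactants: 3 DE aldehyde
Product: 5 DE phenol 3,5-dimethoxy-4-(3,4,5-trimethoxyphenoxy)phenol, via DE formate 4 (not isolated)
Conditions: mCPBA, CH2Cl2, 0 °C to rt; then K2CO3 (cat.), MeOH, rt
Reagents that add atoms: mCPBA (3-chloroperoxybenzoic acid), O=C(OO)c1cccc(Cl)c1
Why: Baeyer–Villiger (Dakin-type) oxidation in which the electron-rich aryl group migrates to oxygen, followed by methanolysis of the aryl formate.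

Step 3
Reactants: 5 DE phenol; 6 2-bromo-3,4,5-trimethoxybenzaldehyde
Product: 7 CDE aldehyde 2-[3,5-dimethoxy-4-(3,4,5-trimethoxyphenoxy)phenoxy]-3,4,5-trimethoxybenzaldehyde
Conditions: CuI (10 mol %), N,N-dimethylglycine hydrochloride (30 mol %), Cs2CO3, dioxane, 100 °C
Reagents that add atoms: none
Why: Ullmann-type copper-catalysed diaryl ether synthesis between an unhindered, electron-rich phenoxide and an aryl bromide whose carbon–bromine bond is activated by the ortho formyl group.

Step 4
Reactants: 7 CDE aldehyde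
Product: 9 CDE phenol 2-[3,5-dimethoxy-4-(3,4,5-trimethoxyphenoxy)phenoxy]-3,4,5-trimethoxyphenol, via CDE formate 8 (not isolated)
Conditions: mCPBA, CH2Cl2, 0 °C to rt; then K2CO3 (cat.), MeOH, rt
Reagents that add atoms: mCPBA (3-chloroperoxybenzoic acid), O=C(OO)c1cccc(Cl)c1
Why: Baeyer–Villiger (Dakin-type) oxidation with migration of the tetraoxygenated aryl group, then methanolysis, turns the activating formyl group into the hydroxyl that will carry the alkyne.

Step 5
Reactants: 9 CDE phenol; 10 trichloroethylene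
Product: 12 CDE (E)-1,2-dichlorovinyl ether 1-[(E)-1,2-dichloroethenyloxy]-2-[3,5-dimethoxy-4-(3,4,5-trimethoxyphenoxy)phenoxy]-3,4,5-trimethoxybenzene, via dichloroacetylene 11 (not isolated)
Conditions: K2CO3, DMF, 70 °C
Reagents that add atoms: none
Why: Elimination–addition vinylation, in which base converts trichloroethylene into dichloroacetylene 11 and the phenoxide adds to it in anti fashion, should give the E dichlorovinyl ether.

Step 6
Reactants: 12 CDE (E)-1,2-dichlorovinyl ether
Product: 15 CDE aryloxyacetylene 1-ethynyloxy-2-[3,5-dimethoxy-4-(3,4,5-trimethoxyphenoxy)phenoxy]-3,4,5-trimethoxybenzene, via chloroethynyl ether 13 (not isolated), via lithium acetylide 14 (not isolated)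
Conditions: n-BuLi (2.5 equiv), Et2O, −78 to −40 °C; then MeOH, −78 °C; kept cold in toluene and used at once
Reagents that add atoms: none
Why: Dehydrochlorination of the dichlorovinyl ether to chloroalkyne 13, lithium–chlorine exchange to acetylide 14 and protonation is the standard dichlorovinyl ether route to ynol ethers.

Step 7
Reactants: 16 dimethyl squarate
Product: 17 racemic 4-hydroxy-2,3-dimethoxycyclobut-2-en-1-one
Conditions: LiAlH(OtBu)3, THF, −78 °C
Reagents that add atoms: none
Why: Selective 1,2-reduction of one ketone by a bulky alkoxyaluminium hydride stops at the hydroxy ketone because the remaining carbonyl is a vinylogous ester; the new stereocentre is formed without control (racemic) and is removed in step 9.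

Step 8
Reactants: 17 racemic 4-hydroxy-2,3-dimethoxycyclobut-2-en-1-one
Product: 18 racemic 2,3-dimethoxy-4-oxocyclobut-2-en-1-yl acetate
Conditions: Ac2O, pyridine, DMAP (cat.), CH2Cl2, 0 °C
Reagents that add atoms: acetic anhydride, CC(=O)OC(C)=O
Why: Nucleophile-catalysed O-acylation under basic conditions avoids the acid-induced ionisation of the hydroxyl that would expel methanol and give the cyclobutenedione.

Step 9
Reactants: 18 racemic 2,3-dimethoxy-4-oxocyclobut-2-en-1-yl acetate
Product: 19 2,3-dimethoxycyclobut-2-en-1-one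
Conditions: Pd(PPh3)4 (5 mol %), n-Bu3SnH (1.1 equiv, slow addition), THF, rt
Reagents that add atoms: none
Why: Palladium-catalysed allylic hydrogenolysis (Tsuji–Trost-type ionisation of the allylic, alpha-keto acetate by zerovalent palladium, then hydride transfer from tin) should deliver hydride to the unsubstituted CH terminus and keep the tetrasubstituted dimethoxy enone.

Step 10
Reactants: 15 CDE aryloxyacetylene; 19 2,3-dimethoxycyclobut-2-en-1-one
Product: 24 BCDE phenol 3-{2-[3,5-dimethoxy-4-(3,4,5-trimethoxyphenoxy)phenoxy]-3,4,5-trimethoxyphenoxy}-4,5-dimethoxyphenol, via vinylketene 20 (not isolated), via cyclobutenone adduct 21 (not isolated), via dienylketene 22 (not isolated), via cyclohexadienone 23 (not isolated)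
Conditions: 19 (2 equiv), toluene, 80 °C then 110 °C, sealed tube, Ar; then K2CO3, MeOH, rt
Reagents that add atoms: none
Why: Thermal 4-electron ring opening of 19 gives vinylketene 20, which undergoes [2+2] cycloaddition with the electron-rich alkyne of 15 so that the ketene carbonyl carbon bonds to the terminal alkyne carbon (B1–B6) and the methoxy-bearing ketene carbon to the aryloxy-bearing carbon (B4–B5), giving cyclobutenone 21. Conrotatory reopening of 21 gives dienylketene 22, and ring B closes by disrotatory 6-electron electrocyclisation (B1–B2) to dienone 23, which tautomerises to phenol 24. The closest known reaction is the Danheiser benzannulation of cyclobutenones with alkoxy- and siloxyacetylenes. No stereocentre is created in 24, and the quaternary centre of racemic 21 disappears on ring opening. The step needs regioselectivity, secured by the oxygen-induced polarisation of the ynol ether that makes its unsubstituted carbon the nucleophile, and inward rotation of the methoxyvinyl group of 21, secured by the outward preference of the methoxy donor on the same carbon. The aryl group on the ynol oxygen has no beta hydrogen, so retro-ene loss of a ketene cannot compete, and the excess of 19 covers acylation of the product phenol by 20, which the carbonate methanolysis reverses.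

Step 11
Reactants: 24 BCDE phenol; 25 2-iodo-1,3,5-trimethoxybenzene
Product: 26 tridecamethyl ether 2-(3-{2-[3,5-dimethoxy-4-(3,4,5-trimethoxyphenoxy)phenoxy]-3,4,5-trimethoxyphenoxy}-4,5-dimethoxyphenoxy)-1,3,5-trimethoxybenzene
Conditions: CuI (20 mol %), picolinic acid (40 mol %), K3PO4, DMSO, 100 °C
Reagents that add atoms: none
Why: Ullmann-type copper-catalysed O-arylation with a ligand system suited to ortho-substituted partners should join the unhindered B1 phenoxide to the aryl iodide that has two ortho methoxy groups.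

Step 12
Reactants: 26 tridecamethyl ether
Product: 27 target CNP0228612.0, 2-(3-{2-[3,5-dihydroxy-4-(3,4,5-trihydroxyphenoxy)phenoxy]-3,4,5-trihydroxyphenoxy}-4,5-dihydroxyphenoxy)benzene-1,3,5-triol
Conditions: BBr3 (20 equiv), CH2Cl2, −78 °C to rt, Ar; then H2O, 0 °C; degassed work-up
Reagents that add atoms: none
Why: Lewis acid-mediated dealkylation of aryl methyl ethers (bromide attacks the methyl group of the boron-complexed ether) should cleave all thirteen methyl ethers and leave the diaryl ether bonds intact.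

Compound list
1 | syringaldehyde (4-hydroxy-3,5-dimethoxybenzaldehyde) | O=Cc1cc(OC)c(O)c(OC)c1 | starting material
2 | 3,4,5-trimethoxyphenylboronic acid | OB(O)c1cc(OC)c(OC)c(OC)c1 | starting material
3 | DE aldehyde, 3,5-dimethoxy-4-(3,4,5-trimethoxyphenoxy)benzaldehyde | O=Cc1cc(OC)c(Oc2cc(OC)c(OC)c(OC)c2)c(OC)c1 | intermediate
4 | DE formate, 3,5-dimethoxy-4-(3,4,5-trimethoxyphenoxy)phenyl formate | O=COc1cc(OC)c(Oc2cc(OC)c(OC)c(OC)c2)c(OC)c1 | intermediate (not isolated)
5 | DE phenol, 3,5-dimethoxy-4-(3,4,5-trimethoxyphenoxy)phenol | Oc1cc(OC)c(Oc2cc(OC)c(OC)c(OC)c2)c(OC)c1 | intermediate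
6 | 2-bromo-3,4,5-trimethoxybenzaldehyde | O=Cc1cc(OC)c(OC)c(OC)c1Br | starting material
7 | CDE aldehyde, 2-[3,5-dimethoxy-4-(3,4,5-trimethoxyphenoxy)phenoxy]-3,4,5-trimethoxybenzaldehyde | O=Cc1cc(OC)c(OC)c(OC)c1Oc1cc(OC)c(Oc2cc(OC)c(OC)c(OC)c2)c(OC)c1 | intermediate
8 | CDE formate, formate ester of 9 | O=COc1cc(OC)c(OC)c(OC)c1Oc1cc(OC)c(Oc2cc(OC)c(OC)c(OC)c2)c(OC)c1 | intermediate (not isolated)
9 | CDE phenol, 2-[3,5-dimethoxy-4-(3,4,5-trimethoxyphenoxy)phenoxy]-3,4,5-trimethoxyphenol | Oc1cc(OC)c(OC)c(OC)c1Oc1cc(OC)c(Oc2cc(OC)c(OC)c(OC)c2)c(OC)c1 | intermediate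
10 | trichloroethylene | ClC=C(Cl)Cl | starting material
11 | dichloroacetylene | ClC#CCl | intermediate (not isolated)
12 | CDE (E)-1,2-dichlorovinyl ether (the two chlorines trans) | Cl/C=C(/Cl)Oc1cc(OC)c(OC)c(OC)c1Oc1cc(OC)c(Oc2cc(OC)c(OC)c(OC)c2)c(OC)c1 | intermediate
13 | CDE chloroethynyl ether | ClC#COc1cc(OC)c(OC)c(OC)c1Oc1cc(OC)c(Oc2cc(OC)c(OC)c(OC)c2)c(OC)c1 | intermediate (not isolated)
14 | lithium acetylide of 15 | [Li]C#COc1cc(OC)c(OC)c(OC)c1Oc1cc(OC)c(Oc2cc(OC)c(OC)c(OC)c2)c(OC)c1 | intermediate (not isolated)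
15 | CDE aryloxyacetylene, 1-ethynyloxy-2-[3,5-dimethoxy-4-(3,4,5-trimethoxyphenoxy)phenoxy]-3,4,5-trimethoxybenzene | C#COc1cc(OC)c(OC)c(OC)c1Oc1cc(OC)c(Oc2cc(OC)c(OC)c(OC)c2)c(OC)c1 | intermediate
16 | dimethyl squarate | COC1=C(OC)C(=O)C1=O | starting material
17 | racemic 4-hydroxy-2,3-dimethoxycyclobut-2-en-1-one | COC1=C(OC)C(=O)C1O | intermediate
18 | racemic 2,3-dimethoxy-4-oxocyclobut-2-en-1-yl acetate | COC1=C(OC)C(=O)C1OC(C)=O | intermediate
19 | 2,3-dimethoxycyclobut-2-en-1-one | COC1=C(OC)C(=O)C1 | intermediate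
20 | vinylketene, 2,3-dimethoxybuta-1,3-dien-1-one | C=C(OC)C(OC)=C=O | intermediate (not isolated)
21 | cyclobutenone adduct, racemic 3-(CDE-aryloxy)-4-methoxy-4-(1-methoxyethenyl)cyclobut-2-en-1-one | C=C(OC)C1(OC)C(=O)C=C1Oc1cc(OC)c(OC)c(OC)c1Oc1cc(OC)c(Oc2cc(OC)c(OC)c(OC)c2)c(OC)c1 | intermediate (not isolated)
22 | (Z)-dienylketene, 3-(CDE-aryloxy)-4,5-dimethoxyhexa-1,3,5-trien-1-one, ketene and methoxyvinyl groups cis | C=C(OC)/C(OC)=C(\C=C=O)Oc1cc(OC)c(OC)c(OC)c1Oc1cc(OC)c(Oc2cc(OC)c(OC)c(OC)c2)c(OC)c1 | intermediate (not isolated)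
23 | cyclohexadienone, 3-(CDE-aryloxy)-4,5-dimethoxycyclohexa-2,4-dien-1-one | O=C1CC(OC)=C(OC)C(Oc2cc(OC)c(OC)c(OC)c2Oc2cc(OC)c(Oc3cc(OC)c(OC)c(OC)c3)c(OC)c2)=C1 | intermediate (not isolated)
24 | BCDE phenol, 3-{2-[3,5-dimethoxy-4-(3,4,5-trimethoxyphenoxy)phenoxy]-3,4,5-trimethoxyphenoxy}-4,5-dimethoxyphenol | Oc1cc(OC)c(OC)c(Oc2cc(OC)c(OC)c(OC)c2Oc2cc(OC)c(Oc3cc(OC)c(OC)c(OC)c3)c(OC)c2)c1 | intermediate
25 | 2-iodo-1,3,5-trimethoxybenzene | COc1cc(OC)c(I)c(OC)c1 | starting material
26 | tridecamethyl ether of the target | COc1cc(OC)c(Oc2cc(OC)c(OC)c(Oc3cc(OC)c(OC)c(OC)c3Oc3cc(OC)c(Oc4cc(OC)c(OC)c(OC)c4)c(OC)c3)c2)c(OC)c1 | intermediate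
27 | CNP0228612.0 | Oc1cc(O)c(Oc2cc(O)c(O)c(Oc3cc(O)c(O)c(O)c3Oc3cc(O)c(Oc4cc(O)c(O)c(O)c4)c(O)c3)c2)c(O)c1 | target

Total step count: 12. Longest linear sequence: 9 steps (steps 1 to 6, then 10, 11 and 12); steps 7 to 9 form the second branch.

Steps most likely to fail

1. Step 10. The terminal aryloxyacetylene may oligomerise or hydrate before the vinylogous-ester cyclobutenone has opened, and the transient ketene may be consumed by acylating the product phenol. The fallback attaches ring B as a whole and does not build it. It sets out from 9: Ullmann coupling with 3-bromo-4,5-dimethoxybenzaldehyde (CuI, N,N-dimethylglycine hydrochloride, Cs2CO3, dioxane, 100 °C) should give the BCDE aldehyde F1. Baeyer–Villiger oxidation with mCPBA gives the BCDE formate F2, and methanolysis (K2CO3, MeOH) comes back to the route at 24.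

2. Step 9. Hydride may be transferred to the methoxy-bearing end of the allyl unit, which would give the transposed 3,4-dimethoxy isomer, or the tin hydride may go on to reduce the enone. The fallback is a radical deoxygenation that sets out from 17: O-phenyl chlorothionoformate and pyridine in CH2Cl2 give the racemic O-(2,3-dimethoxy-4-oxocyclobut-2-en-1-yl) O-phenyl thiocarbonate F3. Barton–McCombie reduction with (Me3Si)3SiH and Et3B/air in toluene at rt comes back to the route at 19.

3. Step 11. Copper insertion at the carbon flanked by two methoxy groups of the electron-rich iodide may be slow, so that reductive loss of iodine and decomposition of the phenoxide take over. The fallback brings ring A in as an aldehyde-activated electrophile and installs its fourth oxygen afterwards. It sets out from 24: Ullmann coupling with 4-bromo-3,5-dimethoxybenzaldehyde under the conditions of step 3 should give the pentaaryl aldehyde F4. Baeyer–Villiger oxidation with mCPBA gives the pentaaryl formate F5, and methanolysis gives the ring A phenol F6, which has twelve methyl ethers. Treatment with BBr3 as in step 12 comes back to the route at 27.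

Further compounds
F1 | step 10 | BCDE aldehyde, 3-{2-[3,5-dimethoxy-4-(3,4,5-trimethoxyphenoxy)phenoxy]-3,4,5-trimethoxyphenoxy}-4,5-dimethoxybenzaldehyde | O=Cc1cc(OC)c(OC)c(Oc2cc(OC)c(OC)c(OC)c2Oc2cc(OC)c(Oc3cc(OC)c(OC)c(OC)c3)c(OC)c2)c1
F2 | step 10 | BCDE formate, formate ester of 24 | O=COc1cc(OC)c(OC)c(Oc2cc(OC)c(OC)c(OC)c2Oc2cc(OC)c(Oc3cc(OC)c(OC)c(OC)c3)c(OC)c2)c1
F3 | step 9 | racemic O-(2,3-dimethoxy-4-oxocyclobut-2-en-1-yl) O-phenyl thiocarbonate | COC1=C(OC)C(=O)C1OC(=S)Oc1ccccc1
F4 | step 11 | pentaaryl aldehyde, 4-(BCDE-aryloxy)-3,5-dimethoxybenzaldehyde | O=Cc1cc(OC)c(Oc2cc(OC)c(OC)c(Oc3cc(OC)c(OC)c(OC)c3Oc3cc(OC)c(Oc4cc(OC)c(OC)c(OC)c4)c(OC)c3)c2)c(OC)c1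
F5 | step 11 | pentaaryl formate, formate ester of F6 | O=COc1cc(OC)c(Oc2cc(OC)c(OC)c(Oc3cc(OC)c(OC)c(OC)c3Oc3cc(OC)c(Oc4cc(OC)c(OC)c(OC)c4)c(OC)c3)c2)c(OC)c1
F6 | step 11 | ring A phenol, 4-(BCDE-aryloxy)-3,5-dimethoxyphenol (dodecamethyl ether of the target) | Oc1cc(OC)c(Oc2cc(OC)c(OC)c(Oc3cc(OC)c(OC)c(OC)c3Oc3cc(OC)c(Oc4cc(OC)c(OC)c(OC)c4)c(OC)c3)c2)c(OC)c1
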